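**Strategy.** The synthesis rests on disconnecting ring B at C6–C7. Because the C6 oxygen sits β to C8 in ring B, a C8 ketone turns this bond into an aldol bond, and the quaternary, non-epimerisable C10 can steer everything else. One operation closes ring B from a 6,7-seco keto aldehyde, fixes the equatorial 6α-carbinol and lets C9 settle into the equatorial 9β arrangement of a trans-decalin. The precursor is a ring A cyclohexane carrying the C5 aldehyde (already trans to the C9 branch), the C10 methyl and a C9 carbon bearing the acetyl group (C8, C7) and the dioxolane-protected oxobutyl chain.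

Key step: step 10

Assumption: labdane numbering is used throughout (ring A = C1–C5 and C10, ring B = C5–C10, side chain C11–C13, C17 on C8, C20 on C10). The sense of induction in step 2 is taken to follow the parent 2-methylcyclohexanone case, where the (S)-ligand gives the (S)-ketone, so the (R)-ligand is used. Enantiomeric purity is to be completed, if needed, by one crystallisation of acid 8 as a salt with a chiral amine.

**Route**

Step 1
Reactants: 1 2,2,6-trimethylcyclohexan-1-one; 2 allyl chloroformate
Product: 3 allyl 2,6,6-trimethylcyclohex-1-en-1-yl carbonate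
Conditions: LiHMDS, THF, 0 °C; TMEDA, then 2, −78 → 20 °C
Reagents that add atoms: none
Why: The ketone can be deprotonated only at its single α-hydrogen, and the resulting tetrasubstituted lithium enolate is acylated on oxygen by the chloroformate in the presence of TMEDA (enol carbonate formation).

Step 2
Reactants: 3 allyl 2,6,6-trimethylcyclohex-1-en-1-yl carbonate
Product: 4 (R)-2-allyl-2,6,6-trimethylcyclohexan-1-one
Conditions: Pd2(dba)3 (2.5 mol %), (R)-t-BuPHOX (6 mol %), THF, 25 °C
Reagents that add atoms: none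
Why: The enol carbonate ionises on zerovalent palladium, loses CO2, and the palladium-bound enolate is allylated at carbon inside the chiral pocket of the PHOX ligand (decarboxylative asymmetric allylic alkylation), which creates the quaternary C10 with the β-methyl configuration of the target.

Step 3
Reactants: 4 (R)-2-allyl-2,6,6-trimethylcyclohexan-1-one
Product: 6 (R)-1-allyl-1,3,3-trimethyl-2-methylidenecyclohexane, via β-silyl carbinol 5 (not isolated)
Conditions: Me3SiCH2Li, THF/pentane, 0 → 40 °C; then 1 M HCl (aq), 25 °C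
Reagents that add atoms: (trimethylsilyl)methyllithium, [Li]C[Si](C)(C)C
Why: Peterson olefination, in which the organolithium adds to the hindered but non-enolisable C5 ketone and acid-promoted loss of trimethylsilanol from the β-silyl carbinol (β-silicon-stabilised, so no skeletal shift is expected) gives the exocyclic C5=C6 alkene without touching C10.

Step 4
Reactants: 6 (R)-1-allyl-1,3,3-trimethyl-2-methylidenecyclohexane
Product: 7 (R)-2-(1,3,3-trimethyl-2-methylidenecyclohexyl)acetaldehyde
Conditions: OsO4 (2 mol %), NaIO4, 2,6-lutidine, 1,4-dioxane/H2O, 25 °C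
Reagents that add atoms: osmium tetroxide, O=[Os](=O)(=O)=O; sodium periodate, [Na+].[O-]I(=O)(=O)=O
Why: Lemieux–Johnson cleavage, in which OsO4 should dihydroxylate the open monosubstituted allyl alkene far faster than the C5=C6 alkene buried between the quaternary carbons C4 and C10, and periodate cleaves the diol to the C8 aldehyde.

Step 5
Reactants: 7 (R)-2-(1,3,3-trimethyl-2-methylidenecyclohexyl)acetaldehyde
Product: 8 (R)-2-(1,3,3-trimethyl-2-methylidenecyclohexyl)acetic acid
Conditions: NaClO2, NaH2PO4, 2-methyl-2-butene, t-BuOH/H2O, 0 → 25 °C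
Reagents that add atoms: sodium chlorite, [Na+].[O-]Cl=O
Why: Pinnick oxidation converts the aldehyde to the acid under buffered conditions while the alkene scavenger keeps hypochlorous acid away from the exocyclic alkene.

Step 6
Reactants: 8 (R)-2-(1,3,3-trimethyl-2-methylidenecyclohexyl)acetic acid; 9 2-(2-bromoethyl)-2-methyl-1,3-dioxolane
Product: 10 4-(2-methyl-1,3-dioxolan-2-yl)-2-[(1R)-1,3,3-trimethyl-2-methylidenecyclohexyl]butanoic acid (C9 epimers)
Conditions: LDA (2.3 equiv), THF, 0 → 45 °C; DMPU, 9, n-Bu4NI (0.1 equiv), 0 → 25 °C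
Reagents that add atoms: none
Why: Alkylation of a carboxylic acid dianion, whose enediolate can form only at C9, by SN2 reaction with the primary halide installs C11–C13 as the ketal, and the new C9 centre need not be controlled because it is equilibrated in step 10.

Step 7
Reactants: 10 4-(2-methyl-1,3-dioxolan-2-yl)-2-[(1R)-1,3,3-trimethyl-2-methylidenecyclohexyl]butanoic acid (C9 epimers)
Product: 11 5-(2-methyl-1,3-dioxolan-2-yl)-3-[(1R)-1,3,3-trimethyl-2-methylidenecyclohexyl]pentan-2-one (C9 epimers)
Conditions: MeLi (3.5 equiv), Et2O, 0 → 25 °C; inverse quench into cold aq. NH4Cl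
Reagents that add atoms: methyllithium, [Li]C
Why: Methyllithium adds to the lithium carboxylate to give a geminal dialkoxide that releases the methyl ketone only on quenching (ketone synthesis from a carboxylic acid), so C7 is attached to C8 without over-addition while alkene and ketal stay inert.

Step 8
Reactants: 11 5-(2-methyl-1,3-dioxolan-2-yl)-3-[(1R)-1,3,3-trimethyl-2-methylidenecyclohexyl]pentan-2-one (C9 epimers)
Product: 12 3-[(1S)-2-(hydroxymethyl)-1,3,3-trimethylcyclohexyl]-5-(2-methyl-1,3-dioxolan-2-yl)pentan-2-ol with the hydroxymethyl group cis to the C10 methyl (5α-H; C8 and C9 epimers)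
Conditions: BH3·THF (3 equiv), THF, 0 → 25 °C; then NaOH, H2O2, 0 → 40 °C
Reagents that add atoms: hydrogen peroxide, OO
Why: Hydroboration–oxidation places boron on C6 and delivers hydrogen to C5 on the ring face opposite the two axial methyls on C4 and C10, which should put C6 equatorial and trans to the C9 branch (5α-H), while the ketone is reduced to a carbinol that is reoxidised in step 9.

Step 9
Reactants: 12 3-[(1S)-2-(hydroxymethyl)-1,3,3-trimethylcyclohexyl]-5-(2-methyl-1,3-dioxolan-2-yl)pentan-2-ol
Product: 13 2-[5-(2-methyl-1,3-dioxolan-2-yl)-2-oxopentan-3-yl]-2,6,6-trimethylcyclohexane-1-carbaldehyde, the 6,7-seco keto aldehyde with CHO cis to the C10 methyl (C9 epimers)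
Conditions: (COCl)2, DMSO, CH2Cl2, −78 °C; Et3N, −78 → −20 °C
Reagents that add atoms: none
Why: Swern oxidation converts both alcohols in one operation into the C8 methyl ketone and the hindered C6 aldehyde under non-acidic conditions that leave the ketal and the slowly enolising C5 centre untouched.

Step 10
Reactants: 13 6,7-seco keto aldehyde
Product: 14 13,13-ethylenedioxy-6α-hydroxy-14,15,17-trinorlabdan-8-one (trans-decalin, 9β side chain)
Conditions: K2CO3 (0.5 equiv), MeOH, 0 → 20 °C
Reagents that add atoms: none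
Why: Carbonate in methanol reversibly generates the methyl-side enolate (C7) of the C8 ketone, which adds to the C6 aldehyde and closes ring B as the β-hydroxy ketone; the closest known reaction type is the base-mediated intramolecular aldol cyclisation of 1,5-keto aldehydes to 3-hydroxycyclohexanones. Ring B closes in a 6-(enolexo)-exo-trig mode, and enolisation toward C9 or of the aldehyde at C5 could only lead to four-membered rings, so the regiochemistry is built in. C6 is controlled by the chair transition state and by reversibility, the carbinol oxygen taking the equatorial α position because the axial β position would be syn-diaxial to both the C10 methyl and the 4β-methyl. C9 is controlled thermodynamically, since it remains α to the C8 ketone and epimerises to the equatorial 9β chain, whereas C5 arrives correctly configured from step 8 and is locked into the trans ring fusion against the non-epimerisable quaternary C10. The selectivity needed is addition without loss of water and without reaction at C13: the equatorial C6–O bond is poorly aligned for E1cB elimination at 0–20 °C, and the dioxolane removes the second methyl ketone that could otherwise compete.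

Step 11
Reactants: 14 13,13-ethylenedioxy-6α-hydroxy-14,15,17-trinorlabdan-8-one
Product: 15 13,13-ethylenedioxy-6α-(triethylsilyloxy)-14,15,17-trinorlabdan-8-one
Conditions: TESOTf, 2,6-lutidine, CH2Cl2, −78 °C
Reagents that add atoms: triethylsilyl trifluoromethanesulfonate, CC[Si](CC)(CC)OS(=O)(=O)C(F)(F)F
Why: Silylation of the hindered equatorial 6α-hydroxyl with a silyl triflate and a non-nucleophilic base is fast at low temperature and blocks retro-aldol cleavage in the enolate chemistry that follows.

Step 12
Reactants: 15 13,13-ethylenedioxy-6α-(triethylsilyloxy)-14,15,17-trinorlabdan-8-one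
Product: 16 13,13-ethylenedioxy-6α-(triethylsilyloxy)-14,15,17-trinorlabd-7-en-8-yl trifluoromethanesulfonate
Conditions: KHMDS, THF, −78 °C; PhNTf2, −78 → −40 °C
Reagents that add atoms: N-phenylbis(trifluoromethanesulfonimide), O=S(=O)(N(c1ccccc1)S(=O)(=O)C(F)(F)F)C(F)(F)F
Why: Kinetic deprotonation by the bulky amide takes place at the C7 methylene instead of the tertiary, neopentylic C9–H, and O-sulfonylation of the enolate gives the Δ7 enol triflate, the equatorial 6-silyloxy group being badly aligned for β-elimination at −78 °C.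

Step 13
Reactants: 16 13,13-ethylenedioxy-6α-(triethylsilyloxy)-14,15,17-trinorlabd-7-en-8-yl trifluoromethanesulfonate
Product: 17 13,13-ethylenedioxy-6α-(triethylsilyloxy)-14,15-dinorlabd-7-ene
Conditions: Me2CuLi (from CuI and MeLi), THF, −20 → 0 °C
Reagents that add atoms: lithium dimethylcuprate, [Li+].C[Cu-]C
Why: Cross-coupling of an enol triflate with a lithium dialkylcuprate replaces the triflate by methyl without moving the double bond, which installs C17 on C8.

Step 14
Reactants: 17 13,13-ethylenedioxy-6α-(triethylsilyloxy)-14,15-dinorlabd-7-ene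
Product: 18 13,13-ethylenedioxy-6α-(triethylsilyloxy)-14,15-dinorlabdane-7α,8α-diol
Conditions: OsO4 (5–10 mol %), NMO, acetone/H2O, 25 °C
Reagents that add atoms: osmium tetroxide, O=[Os](=O)(=O)=O; N-methylmorpholine N-oxide, C[N+]1([O-])CCOCC1; water, O
Why: Catalytic syn-dihydroxylation should occur from the α face because the axial C10 methyl shields the β face at C8, which sets the 8α-hydroxyl and 8β-methyl of the target together with a 7α-hydroxyl that is corrected in steps 15 and 18.

Step 15
Reactants: 18 13,13-ethylenedioxy-6α-(triethylsilyloxy)-14,15-dinorlabdane-7α,8α-diol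
Product: 19 13,13-ethylenedioxy-8α-hydroxy-6α-(triethylsilyloxy)-14,15-dinorlabdan-7-one
Conditions: (COCl)2, DMSO, CH2Cl2, −78 °C; Et3N, −78 → 0 °C
Reagents that add atoms: none
Why: Swern oxidation can affect only the secondary 7α-alcohol, because the 8-hydroxyl is tertiary, and it avoids glycol cleavage while erasing the wrong C7 configuration.

Step 16
Reactants: 19 13,13-ethylenedioxy-8α-hydroxy-6α-(triethylsilyloxy)-14,15-dinorlabdan-7-one
Product: 21 8α,13-epoxy-6α-hydroxy-14,15-dinorlabd-12-en-7-one (cyclic enol ether), via hydroxy diketone 20 (not isolated)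
Conditions: 1 M HCl (aq), THF, 25 °C; then PPTS (0.1 equiv), toluene, 4 Å MS, 60 °C
Reagents that add atoms: none
Why: Aqueous acid removes the silyl ether and the dioxolane, and the freed C13 ketone is captured by the tertiary 8α-hydroxyl as a six-membered hemiketal that dehydrates to the endocyclic enol ether (cyclodehydration of a δ-hydroxy ketone), which masks C13 and fixes the enol position at C12.

Step 17
Reactants: 21 8α,13-epoxy-6α-hydroxy-14,15-dinorlabd-12-en-7-one
Product: 22 6α-acetoxy-8α,13-epoxy-14,15-dinorlabd-12-en-7-one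
Conditions: Ac2O, pyridine, DMAP (0.1 equiv), CH2Cl2, 25 °C
Reagents that add atoms: acetic anhydride, CC(=O)OC(C)=O
Why: DMAP-catalysed acetylation meets only one free hydroxyl (6α-OH), because C7 is still a ketone and O8 is tied up in the enol ether, so no choice between O6 and O7 has to be made.

Step 18
Reactants: 22 6α-acetoxy-8α,13-epoxy-14,15-dinorlabd-12-en-7-one
Product: 23 6α-acetoxy-8α,13-epoxy-14,15-dinorlabd-12-en-7β-ol
Conditions: NaBH4, MeOH/THF, −40 → 0 °C; pH 7 buffer
Reagents that add atoms: none
Why: Borohydride reduction of the cyclohexanone should deliver hydride to C7 along the axial α trajectory because the axial 8β-methyl blocks the β face, giving the equatorial 7β-alcohol, while the enol ether is inert to hydride and the low temperature is meant to suppress acetyl migration.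

Step 19
Reactants: 23 6α-acetoxy-8α,13-epoxy-14,15-dinorlabd-12-en-7β-ol
Product: 27 6α-acetoxy-7β,8α-dihydroxy-14,15-dinorlabd-11(E)-en-13-one (target, CNP0136046.1), via chloro selenide 24 (not isolated), via seleno ketone 25 (not isolated), via selenoxide 26 (not isolated)
Conditions: PhSeCl, CH2Cl2, −78 °C; sat. aq. NaHCO3, 0 °C; then 30% H2O2, pyridine, 0 → 25 °C
Reagents that add atoms: water, O
Why: Electrophilic selenenylation of the enol ether at C12 and hydrolysis of the chloro ether give the open-chain α-phenylseleno ketone regiospecifically, and oxidation followed by syn-elimination of the selenoxide toward C11 (selenoxide elimination) should give the E-enone, which can no longer close onto the 8-hydroxyl.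

**Compound list**

1 | 2,2,6-trimethylcyclohexan-1-one (racemic) | CC1CCCC(C)(C)C1=O | starting material
2 | allyl chloroformate | C=CCOC(=O)Cl | starting material
3 | allyl 2,6,6-trimethylcyclohex-1-en-1-yl carbonate | C=CCOC(=O)OC1=C(C)CCCC1(C)C | intermediate
4 | (R)-2-allyl-2,6,6-trimethylcyclohexan-1-one | C=CC[C@@]1(C)CCCC(C)(C)C1=O | intermediate
5 | (2R)-2-allyl-2,6,6-trimethyl-1-[(trimethylsilyl)methyl]cyclohexan-1-ol (carbinol epimers, not isolated) | C=CC[C@@]1(C)CCCC(C)(C)C1(O)C[Si](C)(C)C | intermediate
6 | (R)-1-allyl-1,3,3-trimethyl-2-methylidenecyclohexane | C=CC[C@@]1(C)CCCC(C)(C)C1=C | intermediate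
7 | (R)-2-(1,3,3-trimethyl-2-methylidenecyclohexyl)acetaldehyde | O=CC[C@@]1(C)CCCC(C)(C)C1=C | intermediate
8 | (R)-2-(1,3,3-trimethyl-2-methylidenecyclohexyl)acetic acid | OC(=O)C[C@@]1(C)CCCC(C)(C)C1=C | intermediate
9 | 2-(2-bromoethyl)-2-methyl-1,3-dioxolane | CC1(CCBr)OCCO1 | starting material
10 | 4-(2-methyl-1,3-dioxolan-2-yl)-2-[(1R)-1,3,3-trimethyl-2-methylidenecyclohexyl]butanoic acid (C9 epimers; the epimer that maps onto 14 is drawn) | CC1(OCCO1)CC[C@H]([C@@]2(C)CCCC(C)(C)C2=C)C(O)=O | intermediate
11 | 5-(2-methyl-1,3-dioxolan-2-yl)-3-[(1R)-1,3,3-trimethyl-2-methylidenecyclohexyl]pentan-2-one (C9 epimers; productive epimer drawn) | CC1(OCCO1)CC[C@H]([C@@]2(C)CCCC(C)(C)C2=C)C(C)=O | intermediate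
12 | 3-[(1S)-2-(hydroxymethyl)-1,3,3-trimethylcyclohexyl]-5-(2-methyl-1,3-dioxolan-2-yl)pentan-2-ol, hydroxymethyl cis to the C10 methyl (C8 carbinol epimers, C9 epimers; productive C9 epimer drawn) | CC1(OCCO1)CC[C@H]([C@@]2(C)CCCC(C)(C)[C@@H]2CO)C(C)O | intermediate
13 | 2-[5-(2-methyl-1,3-dioxolan-2-yl)-2-oxopentan-3-yl]-2,6,6-trimethylcyclohexane-1-carbaldehyde, 6,7-seco keto aldehyde, CHO cis to the C10 methyl (C9 epimers; productive epimer drawn) | CC1(OCCO1)CC[C@H]([C@@]2(C)CCCC(C)(C)[C@@H]2C=O)C(C)=O | intermediate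
14 | 13,13-ethylenedioxy-6α-hydroxy-14,15,17-trinorlabdan-8-one | CC1(OCCO1)CC[C@H]1C(=O)C[C@H](O)[C@H]2C(C)(C)CCC[C@@]21C | intermediate
15 | 13,13-ethylenedioxy-6α-(triethylsilyloxy)-14,15,17-trinorlabdan-8-one | CC1(OCCO1)CC[C@H]1C(=O)C[C@H](O[Si](CC)(CC)CC)[C@H]2C(C)(C)CCC[C@@]21C | intermediate
16 | 13,13-ethylenedioxy-6α-(triethylsilyloxy)-14,15,17-trinorlabd-7-en-8-yl trifluoromethanesulfonate | CC1(OCCO1)CC[C@H]1C(OS(=O)(=O)C(F)(F)F)=C[C@H](O[Si](CC)(CC)CC)[C@H]2C(C)(C)CCC[C@@]21C | intermediate
17 | 13,13-ethylenedioxy-6α-(triethylsilyloxy)-14,15-dinorlabd-7-ene | CC1(OCCO1)CC[C@H]1C(C)=C[C@H](O[Si](CC)(CC)CC)[C@H]2C(C)(C)CCC[C@@]21C | intermediate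
18 | 13,13-ethylenedioxy-6α-(triethylsilyloxy)-14,15-dinorlabdane-7α,8α-diol | CC1(OCCO1)CC[C@H]1[C@](C)(O)[C@H](O)[C@H](O[Si](CC)(CC)CC)[C@H]2C(C)(C)CCC[C@@]21C | intermediate
19 | 13,13-ethylenedioxy-8α-hydroxy-6α-(triethylsilyloxy)-14,15-dinorlabdan-7-one | CC1(OCCO1)CC[C@H]1[C@](C)(O)C(=O)[C@H](O[Si](CC)(CC)CC)[C@H]2C(C)(C)CCC[C@@]21C | intermediate
20 | 6α,8α-dihydroxy-14,15-dinorlabdane-7,13-dione (not isolated) | CC(=O)CC[C@H]1[C@](C)(O)C(=O)[C@H](O)[C@H]2C(C)(C)CCC[C@@]21C | intermediate
21 | 8α,13-epoxy-6α-hydroxy-14,15-dinorlabd-12-en-7-one | CC1=CC[C@H]2[C@](C)(O1)C(=O)[C@H](O)[C@H]3C(C)(C)CCC[C@@]32C | intermediate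
22 | 6α-acetoxy-8α,13-epoxy-14,15-dinorlabd-12-en-7-one | CC1=CC[C@H]2[C@](C)(O1)C(=O)[C@H](OC(C)=O)[C@H]3C(C)(C)CCC[C@@]32C | intermediate
23 | 6α-acetoxy-8α,13-epoxy-14,15-dinorlabd-12-en-7β-ol | CC1=CC[C@H]2[C@](C)(O1)[C@@H](O)[C@H](OC(C)=O)[C@H]3C(C)(C)CCC[C@@]32C | intermediate
24 | 6α-acetoxy-13-chloro-8α,13-epoxy-12-(phenylselanyl)-14,15-dinorlabdan-7β-ol (C12/C13 epimers, not isolated) | CC1(Cl)C([Se]c2ccccc2)C[C@H]2[C@](C)(O1)[C@@H](O)[C@H](OC(C)=O)[C@H]3C(C)(C)CCC[C@@]32C | intermediate
25 | 6α-acetoxy-7β,8α-dihydroxy-12-(phenylselanyl)-14,15-dinorlabdan-13-one (C12 epimers, not isolated) | CC(=O)C([Se]c1ccccc1)C[C@H]1[C@](C)(O)[C@@H](O)[C@H](OC(C)=O)[C@H]2C(C)(C)CCC[C@@]21C | intermediate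
26 | 6α-acetoxy-7β,8α-dihydroxy-12-(phenylseleninyl)-14,15-dinorlabdan-13-one (not isolated) | CC(=O)C([Se](=O)c1ccccc1)C[C@H]1[C@](C)(O)[C@@H](O)[C@H](OC(C)=O)[C@H]2C(C)(C)CCC[C@@]21C | intermediate
27 | 6α-acetoxy-7β,8α-dihydroxy-14,15-dinorlabd-11(E)-en-13-one | CC(=O)/C=C/[C@H]1[C@](C)(O)[C@@H](O)[C@H](OC(C)=O)[C@H]2C(C)(C)CCC[C@@]21C | target

**Step count**

Total steps: 19. Longest linear sequence: 19 (steps 1–19; compound 9 is purchased).

**Steps most likely to fail**

1. Step 10 (ring B closure). What may go wrong: water is lost from the β-hydroxy ketone under the basic conditions, or material that is epimeric at C5 closes to a cis-fused aldol that does not revert. Fallback, setting out from 13: the condensation is driven on purpose (KOH, MeOH, 60 °C) to the trans-fused 13,13-ethylenedioxy-14,15,17-trinorlabd-6-en-8-one F1, in which C5 is γ to the carbonyl and equilibrates through the dienolate. Nucleophilic epoxidation (H2O2, NaOH, MeOH, 0 °C) from the α face, away from the axial C10 and 4β methyls, should give the 6α,7α-epoxy ketone F2. SmI2 (THF/MeOH, −78 °C) cleaves the C7–O bond next to the ketone and brings the route back at 14.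

2. Step 6 (C9 alkylation). What may go wrong: the strongly basic, hindered enediolate removes HBr from the halide faster than it is alkylated. Fallback, setting out from 8: esterification (MeI, K2CO3, DMF) gives the methyl ester F3. Its lithium enolate (LDA, THF, −78 °C) is added to 3-(trimethylsilyl)but-3-en-2-one, an α-silyl vinyl ketone that accepts ester enolates in Michael fashion, to give the α-silyl keto ester F4. Desilylation with KF in MeOH gives the keto ester F5. Ketalisation of the only ketone (ethylene glycol, PPTS, benzene, water separator) gives the ketal ester F6, and saponification (LiOH, THF/MeOH/H2O, 50 °C) rejoins the route at 10.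

3. Step 19 (enone formation). What may go wrong: part of the selenoxide eliminates within the cyclic hemiketal form and gives the cis alkene, or selenenylation and hydrolysis do not go to completion. Fallback, setting out from 23: silylation (TBSOTf, 2,6-lutidine, CH2Cl2, −40 °C) gives the 7-O-TBS enol ether F7. Mild hydrolysis of the enol ether (AcOH/THF/H2O, 25 °C) gives the 7-O-TBS hydroxy ketone F8. Dehydrogenation with 2-iodoxybenzoic acid (DMSO/toluene, 70 °C) can only occur between C11 and C12 of this methyl ketone and should give the E-enone silyl ether F9. HF·pyridine in THF then removes the silyl group and returns the route at 27.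

Further compounds
F1 | step 10 | 13,13-ethylenedioxy-14,15,17-trinorlabd-6-en-8-one | CC1(OCCO1)CC[C@H]1C(=O)C=C[C@H]2C(C)(C)CCC[C@@]21C
F2 | step 10 | 6α,7α-epoxy-13,13-ethylenedioxy-14,15,17-trinorlabdan-8-one | CC1(OCCO1)CC[C@H]1C(=O)[C@@H]3O[C@@H]3[C@H]2C(C)(C)CCC[C@@]21C
F3 | step 6 | methyl (R)-2-(1,3,3-trimethyl-2-methylidenecyclohexyl)acetate | COC(=O)C[C@@]1(C)CCCC(C)(C)C1=C
F4 | step 6 | methyl 5-oxo-4-(trimethylsilyl)-2-[(1R)-1,3,3-trimethyl-2-methylidenecyclohexyl]hexanoate | CC(=O)C([Si](C)(C)C)C[C@H]([C@@]1(C)CCCC(C)(C)C1=C)C(=O)OC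
F5 | step 6 | methyl 5-oxo-2-[(1R)-1,3,3-trimethyl-2-methylidenecyclohexyl]hexanoate | CC(=O)CC[C@H]([C@@]1(C)CCCC(C)(C)C1=C)C(=O)OC
F6 | step 6 | methyl 4-(2-methyl-1,3-dioxolan-2-yl)-2-[(1R)-1,3,3-trimethyl-2-methylidenecyclohexyl]butanoate | CC1(OCCO1)CC[C@H]([C@@]2(C)CCCC(C)(C)C2=C)C(=O)OC
F7 | step 19 | 6α-acetoxy-7β-(tert-butyldimethylsilyloxy)-8α,13-epoxy-14,15-dinorlabd-12-ene | CC1=CC[C@H]2[C@](C)(O1)[C@@H](O[Si](C)(C)C(C)(C)C)[C@H](OC(C)=O)[C@H]3C(C)(C)CCC[C@@]32C
F8 | step 19 | 6α-acetoxy-7β-(tert-butyldimethylsilyloxy)-8α-hydroxy-14,15-dinorlabdan-13-one | CC(=O)CC[C@H]1[C@](C)(O)[C@@H](O[Si](C)(C)C(C)(C)C)[C@H](OC(C)=O)[C@H]2C(C)(C)CCC[C@@]21C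
F9 | step 19 | 6α-acetoxy-7β-(tert-butyldimethylsilyloxy)-8α-hydroxy-14,15-dinorlabd-11(E)-en-13-one | CC(=O)/C=C/[C@H]1[C@](C)(O)[C@@H](O[Si](C)(C)C(C)(C)C)[C@H](OC(C)=O)[C@H]2C(C)(C)CCC[C@@]21C
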